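**Plan**

- Locants are eudesmane locants of the target: ring A = C1–C5 and C10, ring B = C5–C10, C14 is the methyl on C10, C15 sits on C4, and the side chain C11(=C13)–C12 sits on C7.
- Retrosynthesis: cut the C15–O ester bond (Mitsunobu) and take C12 and C15 back to a nitrile and a methyl ester; cut C5–C10 and C1–C2 (intramolecular Diels–Alder); re-form C2–C5 to fold the diene into a cyclobutene; cut C2–C3 and C4–C5 ([2+2] with methyl propiolate); C10=C1 and C5=C2 come from two carbonyl groups, and these from ozonolysis of the C5=C10 alkene of (R)-limonene.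
- The feature that allows this: ring A is a cyclohexene whose C3=C4 bond is flanked by C2 and the ring-fusion carbon C5 and carries the only oxidised carbon, C15, on C4. C2–C5 with C15 is therefore a 2-carboxy-1,3-diene, which can be stored as a cyclobut-1-enecarboxylate and released by heat.
- Forward: the six-membered ring of limonene (the future ring B) is opened, its two ends are turned into the C10=C1 alkene and the cyclobutene, and one thermal operation re-closes ring B and grows the four-membered ring by two atoms (C1, C10) into ring A.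
- Stereochemistry: C7 comes unchanged from (R)-limonene; C5 and C10 are set in the cycloaddition by a chair-like anti transition state with the C7 group equatorial; the Z-alkene comes from a Z-selective Horner–Wadsworth–Emmons reaction.
- The side chain is carried as a conjugated nitrile (an inert, electron-poor alkene), so the main line needs no protecting group.

Key step: step 7

**Route**

Step 1
Reactants: 1 (R)-(+)-limonene, (4R)-1-methyl-4-(prop-1-en-2-yl)cyclohex-1-ene
Product: 4 2-[(1R)-4-methylcyclohex-3-en-1-yl]prop-2-en-1-ol, via allyllithium 2 (not isolated), via allylboronate 3 (not isolated)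
Conditions: n-BuLi, TMEDA, hexane, 25 °C; B(OMe)3, THF, −78 °C; H2O2, NaOH, H2O, 0 °C
Reagents that add atoms: hydrogen peroxide, OO
Why: Kinetic allylic lithiation of the isopropenyl methyl group by n-BuLi·TMEDA, borylation of the symmetrical 2-substituted allyllithium and oxidation of the C–B bond give the allylic alcohol, and the C7 stereocentre of (R)-limonene is not touched.

Step 2
Reactants: 4 2-[(1R)-4-methylcyclohex-3-en-1-yl]prop-2-en-1-ol
Product: 7 2-[(1R)-4-methylcyclohex-3-en-1-yl]prop-2-enenitrile, via enal 5 (not isolated), via aldimine 6 (not isolated)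
Conditions: MnO2, NH3 (2 M in i-PrOH), MgSO4, THF, 25 °C
Reagents that add atoms: ammonia, N
Why: Tandem oxidation–imination–oxidation with MnO2 and ammonia takes the allylic alcohol to the conjugated nitrile, whose electron-poor alkene will not compete in the ozonolysis, the [2+2] step or the Diels–Alder step; no stereocentre is formed.

Step 3
Reactants: 7 2-[(1R)-4-methylcyclohex-3-en-1-yl]prop-2-enenitrile
Product: 9 (3R)-2-methylidene-6-oxo-3-(2-oxoethyl)heptanenitrile, via ozonide 8 (not isolated)
Conditions: O3 (1 equiv), CH2Cl2, −78 °C; Me2S, −78 → 25 °C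
Reagents that add atoms: ozone, [O-][O+]=O
Why: Ozonolysis with reductive work-up should cleave the electron-rich trisubstituted ring alkene much faster than the cyano-substituted 1,1-disubstituted alkene, opening the future ring B to the C5 aldehyde and the C10 methyl ketone while C7 stays as it is.

Step 4
Reactants: 9 (3R)-2-methylidene-6-oxo-3-(2-oxoethyl)heptanenitrile
Product: 10 (3R)-2-methylidene-6-oxo-3-(prop-2-en-1-yl)heptanenitrile
Conditions: Ph3PCH3Br, KN(SiMe3)2 (slight deficit), THF, 0 °C; then 9, −78 → 0 °C
Reagents that add atoms: methyltriphenylphosphonium bromide, C[P+](c1ccccc1)(c1ccccc1)c1ccccc1.[Br-]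
Why: Wittig methylenation with one equivalent of ylide at low temperature is selective for the aldehyde over the methyl ketone and turns C5 into the vinyl group C5=C2; no stereocentre is formed.

Step 5
Reactants: 10 (3R)-2-methylidene-6-oxo-3-(prop-2-en-1-yl)heptanenitrile; 11 methyl prop-2-ynoate (methyl propiolate)
Product: 12 methyl 4-[(2R)-2-(1-cyanoethenyl)-5-oxohexyl]cyclobut-1-ene-1-carboxylate (both epimers at the ring CH)
Conditions: EtAlCl2 (3 equiv), CH2Cl2, 25 °C
Reagents that add atoms: none
Why: In this Lewis-acid-promoted stepwise [2+2] cycloaddition of a propiolate ester to a monosubstituted alkene, the terminal CH2 (C2) attacks the propiolate β-carbon (C3) and the α-carbon (C4) closes onto C5, so the ester-bearing carbon ends next to the chain-bearing ring carbon; the new C5 centre forms as a mixture, which does not matter because C5 becomes sp2 again in step 7.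

Step 6
Reactants: 12 methyl 4-[(2R)-2-(1-cyanoethenyl)-5-oxohexyl]cyclobut-1-ene-1-carboxylate
Product: 13 methyl 4-[(2R)-2-(1-cyanoethenyl)-5-methylhex-5-en-1-yl]cyclobut-1-ene-1-carboxylate
Conditions: Ph3PCH3Br, KN(SiMe3)2 (slight deficit), THF, 0 °C; then 12, −78 → 0 °C
Reagents that add atoms: methyltriphenylphosphonium bromide, C[P+](c1ccccc1)(c1ccccc1)c1ccccc1.[Br-]
Why: Wittig methylenation of the unhindered methyl ketone at low temperature should be faster than conjugate addition of the ylide to the cyclobutene ester or the acrylonitrile, and it installs the 1,1-disubstituted alkene C10=C1 that carries the future angular methyl C14; no stereocentre is formed.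

Step 7
Reactants: 13 methyl 4-[(2R)-2-(1-cyanoethenyl)-5-methylhex-5-en-1-yl]cyclobut-1-ene-1-carboxylate
Product: 15 methyl (4aR,7R,8aR)-7-(1-cyanoethenyl)-4a-methyl-3,4,4a,5,6,7,8,8a-octahydronaphthalene-1-carboxylate, via diene ester 14 (not isolated)
Conditions: toluene (0.005 M), BHT, sealed tube, 150 °C
Reagents that add atoms: none
Why: Heating opens the cyclobutene by conrotatory 4π-electrocyclic cleavage of the C2–C5 σ-bond with the C5 alkyl chain rotating outward, which gives the (Z)-configured 2-(methoxycarbonyl)-1,3-diene 14 whose tether is trans to the vinyl group, the only geometry from which the tethered alkene can be reached. The electron-poor diene then takes up the electron-rich 1,1-disubstituted alkene C10=C1 in an inverse-demand intramolecular Diels–Alder reaction of the 1,7,9-decatriene type, so that C1 and C10 are in effect inserted into the former C2–C5 bond and the four-membered ring becomes ring A by a two-atom ring expansion. The closest known reactions are the thermal ring opening of cyclobut-1-enecarboxylates to 2-carboalkoxybutadienes and the intramolecular Diels–Alder cyclisation of decatrienes to angular-methyl octalins. Ring B closes through the C5–C10 bond and ring A through the C1–C2 bond in one concerted suprafacial [4+2] event, with the four-carbon tether C6–C9 allowing only the fused mode. C5 and C10 are set together in the chair-like anti transition state, which gives the trans ring fusion with axial C14, and the existing C7 centre fixes their absolute sense because its 1-cyanoethenyl group sits equatorial on the forming chair and so ends cis to C14. The step needs the intramolecular capture to win over dimerisation of 14, which high dilution and slow generation of the diene should secure, and it leaves C3=C4 and the C15 ester exactly where the target needs them.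

Step 8
Reactants: 15 methyl (4aR,7R,8aR)-7-(1-cyanoethenyl)-4a-methyl-3,4,4a,5,6,7,8,8a-octahydronaphthalene-1-carboxylate
Product: 17 2-[(2R,4aR,8aR)-8-(hydroxymethyl)-4a-methyl-1,2,3,4,4a,5,6,8a-octahydronaphthalen-2-yl]prop-2-enal, via aldimine 16 (not isolated)
Conditions: i-Bu2AlH (4 equiv), CH2Cl2, −78 → −40 °C; then 1 M HCl, 0 °C
Reagents that add atoms: water, O
Why: Low-temperature i-Bu2AlH reduction converts the conjugated ester to the allylic alcohol (1,2-reduction) and the conjugated nitrile to the aldimine, which is hydrolysed to the enal on acidic work-up, so C15 and C12 reach their different oxidation levels in one operation; no stereocentre is affected.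

Step 9
Reactants: 18 4-{[tert-butyl(dimethyl)silyl]oxy}benzaldehyde; 19 ethyl 2-(diphenoxyphosphoryl)acetate
Product: 21 ethyl (2Z)-3-(4-{[tert-butyl(dimethyl)silyl]oxy}phenyl)prop-2-enoate, via sodium phosphonate 20 (not isolated)
Conditions: NaH, THF, 0 °C; then 18, −78 °C
Reagents that add atoms: none
Why: In this Z-selective Horner–Wadsworth–Emmons olefination the diaryl phosphonoacetate anion adds to the aromatic aldehyde at −78 °C and eliminates fast, which should give the cis cinnamate under kinetic control.

Step 10
Reactants: 21 ethyl (2Z)-3-(4-{[tert-butyl(dimethyl)silyl]oxy}phenyl)prop-2-enoate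
Product: 22 (2Z)-3-(4-hydroxyphenyl)prop-2-enoic acid
Conditions: LiOH, THF/MeOH/H2O, 0 → 25 °C, dark; then 1 M HCl
Reagents that add atoms: lithium hydroxide, [Li+].[OH-]
Why: Saponification with LiOH cleaves the ethyl ester and the aryl silyl ether in one operation, and the Z double bond should survive in the dark because hydroxide attacks only at the acyl carbon and at silicon.

Step 11
Reactants: 17 2-[(2R,4aR,8aR)-8-(hydroxymethyl)-4a-methyl-1,2,3,4,4a,5,6,8a-octahydronaphthalen-2-yl]prop-2-enal; 22 (2Z)-3-(4-hydroxyphenyl)prop-2-enoic acid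
Product: 23 [(4aR,7R,8aR)-4a-methyl-7-(3-oxoprop-1-en-2-yl)-3,4,4a,5,6,7,8,8a-octahydronaphthalen-1-yl]methyl (2Z)-3-(4-hydroxyphenyl)prop-2-enoate
Conditions: PPh3, DIAD (premixed), THF, 0 °C, dark
Reagents that add atoms: none
Why: In this Mitsunobu esterification the carboxylic acid, far more acidic than the phenol, is the nucleophile and displaces the activated primary allylic C15–OH by SN2, so neither phenol protection nor an acyl-donor form of the Z-acid is needed; no stereocentre is involved.

Step 12
Reactants: 23 [(4aR,7R,8aR)-4a-methyl-7-(3-oxoprop-1-en-2-yl)-3,4,4a,5,6,7,8,8a-octahydronaphthalen-1-yl]methyl (2Z)-3-(4-hydroxyphenyl)prop-2-enoate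
Product: 24 2-[(2R,4aR,8aR)-8-({[(2Z)-3-(4-hydroxyphenyl)prop-2-enoyl]oxy}methyl)-4a-methyl-1,2,3,4,4a,5,6,8a-octahydronaphthalen-2-yl]prop-2-enoic acid
Conditions: NaClO2, NaH2PO4, 2-methylbut-2-ene (large excess), t-BuOH/H2O, 0 °C
Reagents that add atoms: sodium chlorite, [Na+].[O-]Cl=O
Why: The Pinnick chlorite oxidation converts the 2-substituted acrolein into the acrylic acid under buffered conditions that should leave the allylic ester, the Z-cinnamate and both alkenes alone, the hypochlorous acid being trapped by 2-methylbut-2-ene.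

**Compound list**

1 | (R)-(+)-limonene, (4R)-1-methyl-4-(prop-1-en-2-yl)cyclohex-1-ene | C=C(C)[C@@H]1CCC(C)=CC1 | starting material
2 | {2-[(1R)-4-methylcyclohex-3-en-1-yl]prop-2-en-1-yl}lithium (not isolated) | C=C(C[Li])[C@@H]1CCC(C)=CC1 | intermediate
3 | dimethyl {2-[(1R)-4-methylcyclohex-3-en-1-yl]prop-2-en-1-yl}boronate (not isolated) | C=C(CB(OC)OC)[C@@H]1CCC(C)=CC1 | intermediate
4 | 2-[(1R)-4-methylcyclohex-3-en-1-yl]prop-2-en-1-ol | C=C(CO)[C@@H]1CCC(C)=CC1 | intermediate
5 | 2-[(1R)-4-methylcyclohex-3-en-1-yl]prop-2-enal (not isolated) | C=C(C=O)[C@@H]1CCC(C)=CC1 | intermediate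
6 | 2-[(1R)-4-methylcyclohex-3-en-1-yl]prop-2-en-1-imine (not isolated) | C=C(C=N)[C@@H]1CCC(C)=CC1 | intermediate
7 | 2-[(1R)-4-methylcyclohex-3-en-1-yl]prop-2-enenitrile | C=C(C#N)[C@@H]1CCC(C)=CC1 | intermediate
8 | 2-[(3R)-6-methyl-7,8,9-trioxabicyclo[4.2.1]nonan-3-yl]prop-2-enenitrile, secondary ozonide, both bridgehead isomers (not isolated) | C=C(C#N)[C@@H]1CCC2(C)OOC(C1)O2 | intermediate
9 | (3R)-2-methylidene-6-oxo-3-(2-oxoethyl)heptanenitrile | C=C(C#N)[C@@H](CC=O)CCC(C)=O | intermediate
10 | (3R)-2-methylidene-6-oxo-3-(prop-2-en-1-yl)heptanenitrile | C=C(C#N)[C@@H](CC=C)CCC(C)=O | intermediate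
11 | methyl prop-2-ynoate (methyl propiolate) | C#CC(=O)OC | starting material
12 | methyl 4-[(2R)-2-(1-cyanoethenyl)-5-oxohexyl]cyclobut-1-ene-1-carboxylate, both epimers at the ring CH | C=C(C#N)[C@@H](CC1CC=C1C(=O)OC)CCC(C)=O | intermediate
13 | methyl 4-[(2R)-2-(1-cyanoethenyl)-5-methylhex-5-en-1-yl]cyclobut-1-ene-1-carboxylate, both epimers at the ring CH | C=C(C#N)[C@@H](CC1CC=C1C(=O)OC)CCC(C)=C | intermediate
14 | methyl (2Z,5R)-5-(1-cyanoethenyl)-2-ethenyl-8-methylnona-2,8-dienoate (not isolated) | C=C(C#N)[C@@H](C/C=C(/C=C)C(=O)OC)CCC(C)=C | intermediate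
15 | methyl (4aR,7R,8aR)-7-(1-cyanoethenyl)-4a-methyl-3,4,4a,5,6,7,8,8a-octahydronaphthalene-1-carboxylate (trans-fused; 5α-H, 7β side chain, 10β-methyl in eudesmane terms) | C=C(C#N)[C@@H]1CC[C@@]2(C)CCC=C(C(=O)OC)[C@@H]2C1 | intermediate
16 | [(4aR,7R,8aR)-7-(3-iminoprop-1-en-2-yl)-4a-methyl-3,4,4a,5,6,7,8,8a-octahydronaphthalen-1-yl]methanol (not isolated) | C=C(C=N)[C@@H]1CC[C@@]2(C)CCC=C(CO)[C@@H]2C1 | intermediate
17 | 2-[(2R,4aR,8aR)-8-(hydroxymethyl)-4a-methyl-1,2,3,4,4a,5,6,8a-octahydronaphthalen-2-yl]prop-2-enal | C=C(C=O)[C@@H]1CC[C@@]2(C)CCC=C(CO)[C@@H]2C1 | intermediate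
18 | 4-{[tert-butyl(dimethyl)silyl]oxy}benzaldehyde | CC(C)(C)[Si](C)(C)Oc1ccc(C=O)cc1 | starting material
19 | ethyl 2-(diphenoxyphosphoryl)acetate | CCOC(=O)CP(=O)(Oc1ccccc1)Oc1ccccc1 | starting material
20 | sodium salt of the carbanion of ethyl 2-(diphenoxyphosphoryl)acetate (not isolated) | CCOC(=O)[CH-]P(=O)(Oc1ccccc1)Oc1ccccc1.[Na+] | intermediate
21 | ethyl (2Z)-3-(4-{[tert-butyl(dimethyl)silyl]oxy}phenyl)prop-2-enoate | CCOC(=O)/C=C\c1ccc(O[Si](C)(C)C(C)(C)C)cc1 | intermediate
22 | (2Z)-3-(4-hydroxyphenyl)prop-2-enoic acid | OC(=O)/C=C\c1ccc(O)cc1 | intermediate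
23 | [(4aR,7R,8aR)-4a-methyl-7-(3-oxoprop-1-en-2-yl)-3,4,4a,5,6,7,8,8a-octahydronaphthalen-1-yl]methyl (2Z)-3-(4-hydroxyphenyl)prop-2-enoate | C=C(C=O)[C@@H]1CC[C@@]2(C)CCC=C(COC(=O)/C=C\c3ccc(O)cc3)[C@@H]2C1 | intermediate
24 | 2-[(2R,4aR,8aR)-8-({[(2Z)-3-(4-hydroxyphenyl)prop-2-enoyl]oxy}methyl)-4a-methyl-1,2,3,4,4a,5,6,8a-octahydronaphthalen-2-yl]prop-2-enoic acid | C=C(C(=O)O)[C@@H]1CC[C@@]2(C)CCC=C(COC(=O)/C=C\c3ccc(O)cc3)[C@@H]2C1 | target

**Step count and risks**

Total step count: 12. Longest linear sequence: 10 steps (steps 1–8, 11 and 12); steps 9 and 10 form a two-step side branch.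

Step 5. The risk is that the ene reaction (transfer of an allylic hydrogen from C6 to the propiolate) outruns ring closure to the cyclobutene, and that the ketone and the nitrile tie up the Lewis acid. The fallback leaves the [2+2] route and builds the same diene geometry by cross-coupling. It sets out from keto aldehyde 9. Dibromo-olefination of the aldehyde (CBr4, PPh3, CH2Cl2, 0 °C) should give (3R)-3-(3,3-dibromoprop-2-en-1-yl)-2-methylidene-6-oxoheptanenitrile F1. Wittig methylenation of the ketone as in step 6 should give (3R)-3-(3,3-dibromoprop-2-en-1-yl)-6-methyl-2-methylidenehept-6-enenitrile F2. A Stille coupling with tributyl(vinyl)stannane (zerovalent palladium catalyst Pd2(dba)3, tri(2-furyl)phosphine, toluene, 25 °C) is known to take place at the bromide trans to the chain and should give (3R)-3-[(2Z)-3-bromopenta-2,4-dien-1-yl]-6-methyl-2-methylidenehept-6-enenitrile F3. Methoxycarbonylation of the remaining bromide with retention (PdCl2(PPh3)2, CO, MeOH, Et3N, 50 °C) then gives diene ester 14, where the fallback comes back to the route; 14 is heated on to 15 as in step 7.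

Step 7. The risk is that dimerisation or polymerisation of the transient diene ester outruns its capture by the unactivated 1,1-disubstituted alkene, and that the preference for the anti transition state at the ring fusion is incomplete. The fallback separates the two events and replaces the thermal cycloaddition by a metal-mediated one. It sets out from 13, which is opened by brief heating at high dilution (flow thermolysis, about 130 °C) so that diene ester 14 can be isolated. Compound 14 is then cyclised at 25–60 °C with a cationic monovalent rhodium catalyst ([RhCl(cod)]2, AgSbF6, CH2Cl2), which joins unactivated diene–ene pairs through oxidative cyclisation and reductive elimination. The fallback comes back to the route at 15 and makes no new compound.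

Step 11. The risk is Z-to-E isomerisation of the cinnamate through reversible conjugate addition of the phosphine, and alkylation of the phenol instead of the carboxylate. The fallback turns the alcohol into the electrophile and the acid into a plain carboxylate nucleophile, with no phosphine present. It sets out from 17. Mesylation (MsCl, Et3N, CH2Cl2, −20 °C) should give [(4aR,7R,8aR)-4a-methyl-7-(3-oxoprop-1-en-2-yl)-3,4,4a,5,6,7,8,8a-octahydronaphthalen-1-yl]methyl methanesulfonate F4. Displacement with LiBr (acetone, 0 °C) should give 2-[(2R,4aR,8aR)-8-(bromomethyl)-4a-methyl-1,2,3,4,4a,5,6,8a-octahydronaphthalen-2-yl]prop-2-enal F5. F5 is then alkylated by the sodium carboxylate of 22 (NaHCO3, DMF, 25 °C, dark); under bicarbonate the phenol stays protonated. The fallback comes back to the route at 23.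

**Further compounds**

F1 | step 5 | (3R)-3-(3,3-dibromoprop-2-en-1-yl)-2-methylidene-6-oxoheptanenitrile | C=C(C#N)[C@@H](CC=C(Br)Br)CCC(C)=O
F2 | step 5 | (3R)-3-(3,3-dibromoprop-2-en-1-yl)-6-methyl-2-methylidenehept-6-enenitrile | C=C(C#N)[C@@H](CC=C(Br)Br)CCC(C)=C
F3 | step 5 | (3R)-3-[(2Z)-3-bromopenta-2,4-dien-1-yl]-6-methyl-2-methylidenehept-6-enenitrile | C=C(C#N)[C@@H](C/C=C(\Br)C=C)CCC(C)=C
F0 | step 7 | none | none
F4 | step 11 | [(4aR,7R,8aR)-4a-methyl-7-(3-oxoprop-1-en-2-yl)-3,4,4a,5,6,7,8,8a-octahydronaphthalen-1-yl]methyl methanesulfonate | C=C(C=O)[C@@H]1CC[C@@]2(C)CCC=C(COS(C)(=O)=O)[C@@H]2C1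
F5 | step 11 | 2-[(2R,4aR,8aR)-8-(bromomethyl)-4a-methyl-1,2,3,4,4a,5,6,8a-octahydronaphthalen-2-yl]prop-2-enal | C=C(C=O)[C@@H]1CC[C@@]2(C)CCC=C(CBr)[C@@H]2C1
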